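Remark on the chemistry: C3 is the only stereocentre and is S in the target (ranking OH > C4 > C2 > C1′); 4-bromo-3-methoxyphenol is taken as a commercial starting material because it fixes the ring B halogen position without a regiochemically doubtful bromination.

## Analysis of the target

The target is a 3-hydroxyisoflavanone: a chroman-4-one (ring A fused to the dihydropyranone ring C) that carries at C3 a hydroxyl group and ring B. Ring B is a 1,2,3,4-tetrasubstituted arene with 2′-OMe, a 3′-prenyl (3-methylbut-2-en-1-yl) chain and 4′-OH. C3 is a fully substituted carbinol carbon (OH, C4, C2, C1′) with no neighbouring stereocentre, so it has to be set by reagent control. C3 has no hydrogen and cannot epimerise by enolisation, but it is benzylic to a very electron-rich ring and para to a free phenol in the target, so acid can ionise it (loss of water towards the isoflavone or a quinone methide). The prenyl olefin rules out hydrogenation, strong electrophiles and strong protic acid, and an ortho-prenylphenol cyclises to a chroman under acid. The oxygens must be told apart: 5-OH from 7-OMe on ring A, and 2′-OMe from 4′-OH on ring B. The difficulty is therefore to build the quaternary α-ketol enantioselectively and to close ring C without endangering it. The strategy rests on two facts: C4 is an acyl carbon on C4a, ortho to the ring A oxygen O1, and C2–C3 with the C3 oxygen is a masked epoxide. An ester of a 2-arylglycidic acid with the ring A phenol therefore already holds O1, C2, C3, C4 and both arenes.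

## Retrosynthetic reasoning

**22 back to 21.** The last bond cut is the O–Si bond at 4′-O. The free 4′-phenol, flanked by the prenyl chain and para to the C3 carbinol, is the most fragile part of the molecule, so it is unmasked last under buffered fluoride, which harms neither the olefin nor the α-ketol.

**21 back to 20.** The 5-O–CH3 bond is cut next. This lets ring A come from the simple 3,5-dimethoxyphenol 15: only the methoxy group peri to the C4 carbonyl can form a six-membered boron chelate with it, so 5-O is distinguished from 7-O and 2′-O by position, not by a separate protecting-group scheme.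

**20 back to 17.** The key disconnection cuts both bonds that tie ring C to ring A, C4–C4a and O1–C2. Cutting here and not at C3 leaves the stereocentre untouched. Both bonds end on the same arene, so a single ortho-bromophenol ester 17 can deliver them in sequence: metalation at C4a moves the acyl group from O1 to carbon (aryllithium 18 to phenoxide 19), and the freed O1 then opens the epoxide at its methylene. One ring and two skeletal bonds are gained in one flask, and the epoxide serves as both protecting group for the tertiary alcohol and leaving group at C2.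

**17 back to 14 and 16.** The ester C–O bond is the temporary tether; it joins the two halves convergently. Acid 14 carries all of ring B and the stereocentre; phenol 16 carries ring A and the bromine that marks C4a.

**16 back to 15.** The C–Br bond is placed ortho to the hydroxyl of 15, between the oxygen that will become O1 and the one that will become 5-O.

**14 back to 13, 12 and 11.** Two oxidation-level changes relate acid 14 through aldehyde 13 to epoxy alcohol 12. The epoxide C–O bonds of 12 are then cut to reach allylic alcohol 11. This is where C3 is set: the primary hydroxyl of 11 directs a titanium tartrate epoxidation, which gives absolute control and leaves the isolated prenyl olefin alone.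

**11 back to 9 and 10.** The C1′–C3 bond is an sp2–sp2 bond made by cross-coupling arylboronate 9 with 2-bromoallyl alcohol 10, which brings C2, C3 and the future C4 as one three-carbon unit.

**9 back to 7, 6 and 5.** The C–B bond comes from the C–Br bond of 7 through aryllithium 8. Before that, the acetal of 5 is exchanged for the silyl ether (via phenol 6). The acetal is needed to direct metalation, but the silyl ether is the only group that can be removed at the end without acid.

**5 back to 2 and 3, and 2 back to 1.** The aryl–prenyl bond is cut between the two ring B oxygens, where acetal-assisted deprotonation of 2 gives aryllithium 4 for alkylation with prenyl bromide 3. The bromine of 1 is already para to the phenol oxygen, which fixes the substitution pattern of ring B.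

## Alternatives that were turned down

**Alternative 1:** The cut is at C3–O and C2–C3, giving the ring B aryl diazoacetate A1, benzyl alcohol A2 as oxygen donor and formaldehyde A3 as C2. In the forward step a dirhodium tetracarboxylate converts A1 into a carbenoid, A2 adds to form an oxonium ylide, and a chiral phosphoric acid steers its aldol-type capture by A3 to the α-benzyloxy-β-hydroxy ester A4.
- For: C3 is assembled convergently and catalytically from three achiral pieces with its oxygen and both carbon neighbours in place. On convergence at the stereocentre it is at least as good as the chosen route.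
- Against: the carbenoid of A1 sits next to a 2′-methoxy group (1,5 C–H insertion to a dihydrobenzofuran) and shares the molecule with a nucleophilic trisubstituted olefin. A3 is the least developed electrophile for this ylide trapping. The benzyl ether of A4 cannot be removed by hydrogenolysis in the presence of the prenyl group.
- Comparison: the step closes no ring. After A4, O1–C2 and C4–C4a still have to be made in separate operations. The chosen route spends a few more steps before its key step, but that step delivers the whole of ring C.

**Alternative 2:** The cut is at C4a–C5 and C8–C8a, so ring A is grown last on the enantiopure dienophile A5, a 3-aryl-3-hydroxy-5-(phenylsulfinyl)dihydropyranone. Cycloaddition with the siloxy diene A6, then loss of the sulfinyl group as a sulfenic acid and of one methoxy group, would aromatise the new ring to A7, which is structurally the same as compound 21.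
- For: ring A arrives with 5-OH and 7-OMe already differentiated, so no demethylation is needed. On this point it is stronger than the chosen route, which needs a Lewis-acid step near the end.
- Against: A5 must already contain ring C and the C3 carbinol in enantiopure form, so the hard part of the problem is only moved, into a less accessible heterocycle. Its C4a=C8a bond is an enol ether (push–pull) and a poor dienophile even with the sulfinyl group. During aromatisation the C8a–O1 bond can leave instead of the sulfinyl group, opening ring C.
- Comparison: the chosen route uses cheap aromatic building blocks for both rings and a ring closure that cannot expel O1.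

**Alternative 3:** The cut is at C3–C4. The keto aldehyde A8 (a ring A salicylaldehyde ether of the ring B phenacyl unit) would be closed by a chiral triazolium-derived carbene and an amine base. The aldehyde becomes an acyl anion equivalent that adds to the tethered ketone, giving A9 and setting C3 during ring closure.
- For: it is the shortest plan; A8 is only an O-alkylation away from two arenes, and A9 needs a single fluoride step. On step economy and on joining stereocontrol with ring formation it is stronger than the chosen route.
- Against: the ketone is a hindered, electron-rich aryl ketone with an ortho-methoxy group, and the aldehyde has two ortho oxygens, so both partners are deactivated. The α-aryloxy ketone can enolise under the same base and undergo intramolecular aldol condensation to a 2-aroylbenzofuran (Rap–Stoermer pathway). Benzoin additions are reversible, which can erode the configuration.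
- Comparison: the chosen route sets C3 early, on a small molecule, by an epoxidation whose facial sense is predictable and can be checked before the fragments are joined, and its ring closure does not break any bond at C3.

Key step: step 12

## Route

Step 1
Reactants: 1 4-bromo-3-methoxyphenol
Product: 2 1-bromo-2-methoxy-4-(methoxymethoxy)benzene
Conditions: NaH, MOMCl, DMF, 0 °C → rt
Reagents that add atoms: chloromethyl methyl ether, COCCl
Why: Williamson-type O-alkylation of the sodium phenoxide; the methoxymethyl ether is chosen because its acetal oxygen coordinates lithium and directs the metalation of step 2.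

Step 2
Reactants: 2 1-bromo-2-methoxy-4-(methoxymethoxy)benzene; 3 1-bromo-3-methylbut-2-ene (prenyl bromide)
Product: 5 1-bromo-2-methoxy-4-(methoxymethoxy)-3-(3-methylbut-2-en-1-yl)benzene, via 2-lithio derivative 4 (not isolated)
Conditions: LiN(i-Pr)2 (LDA), THF, −78 °C; then 3, −78 → −30 °C
Reagents that add atoms: none
Why: Directed ortho-metalation: the amide base does not exchange the bromine and removes the proton flanked by the methoxy and methoxymethoxy groups, the most acidic and best-coordinated site. The hindered aryllithium is then alkylated at the primary carbon of the allylic bromide (SN2).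

Step 3
Reactants: 5 1-bromo-2-methoxy-4-(methoxymethoxy)-3-(3-methylbut-2-en-1-yl)benzene
Product: 6 4-bromo-3-methoxy-2-(3-methylbut-2-en-1-yl)phenol
Conditions: HCl (1.25 M in MeOH), rt
Reagents that add atoms: none
Why: Acid-catalysed transacetalisation to methanol removes the acetal; at room temperature in dilute methanolic acid an ortho-prenylphenol should neither cyclise nor add HCl, and the exchange is done here, on a simple arene, so that no acid is needed late in the route.

Step 4
Reactants: 6 4-bromo-3-methoxy-2-(3-methylbut-2-en-1-yl)phenol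
Product: 7 [4-bromo-3-methoxy-2-(3-methylbut-2-en-1-yl)phenoxy]triisopropylsilane
Conditions: TIPSCl, imidazole, DMF, rt → 40 °C
Reagents that add atoms: chlorotri(propan-2-yl)silane, CC(C)[Si](Cl)(C(C)C)C(C)C
Why: Standard silylation of a phenol; the triisopropylsilyl ether tolerates organolithiums, the aqueous base of the cross-coupling and BCl3 at low temperature, and is removed at the end by fluoride.

Step 5
Reactants: 7 [4-bromo-3-methoxy-2-(3-methylbut-2-en-1-yl)phenoxy]triisopropylsilane
Product: 9 2-[2-methoxy-3-(3-methylbut-2-en-1-yl)-4-(triisopropylsilyloxy)phenyl]-4,4,5,5-tetramethyl-1,3,2-dioxaborolane, via aryllithium 8 (not isolated)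
Conditions: n-BuLi, THF, −78 °C; then i-PrOB(pin), −78 °C → rt; aq. NH4Cl
Reagents that add atoms: 2-isopropoxy-4,4,5,5-tetramethyl-1,3,2-dioxaborolane, CC(C)OB1OC(C)(C)C(C)(C)O1
Why: Bromine–lithium exchange at −78 °C is much faster than deprotonation of the benzylic-allylic methylene, and the aryllithium is trapped by the borate to give the pinacol boronate.

Step 6
Reactants: 9 the arylboronate of step 5; 10 2-bromoprop-2-en-1-ol
Product: 11 2-[2-methoxy-3-(3-methylbut-2-en-1-yl)-4-(triisopropylsilyloxy)phenyl]prop-2-en-1-ol
Conditions: Pd(dppf)Cl2 (3 mol %), K3PO4, THF/H2O, 60 °C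
Reagents that add atoms: none
Why: Suzuki–Miyaura coupling of an arylboronate with a 1,1-disubstituted vinyl bromide forms C1′–C3; the free allylic hydroxyl is tolerated and the aryl silyl ether should survive phosphate at this temperature.

Step 7
Reactants: 11 2-[2-methoxy-3-(3-methylbut-2-en-1-yl)-4-(triisopropylsilyloxy)phenyl]prop-2-en-1-ol
Product: 12 [(2R)-2-[2-methoxy-3-(3-methylbut-2-en-1-yl)-4-(triisopropylsilyloxy)phenyl]oxiran-2-yl]methanol
Conditions: Ti(OiPr)4 (10 mol %), D-(−)-diisopropyl tartrate (12 mol %), t-BuOOH, 4 Å MS, CH2Cl2, −25 °C; non-acidic work-up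
Reagents that add atoms: tert-butyl hydroperoxide, CC(C)(C)OO
Why: Sharpless asymmetric epoxidation: only the olefin of the titanium-bound allylic alkoxide is oxidised, so the prenyl double bond is spared. D-(−)-tartrate delivers oxygen to the face opposite to that by which L-(+)-tartrate gives (S)-glycidol and (S)-2-methylglycidol, which with the ranking O > ring CH2 > CH2OH > aryl makes the new centre (the future C3) R at this stage.

Step 8
Reactants: 12 the (2R)-epoxy alcohol of step 7
Product: 13 (2S)-2-[2-methoxy-3-(3-methylbut-2-en-1-yl)-4-(triisopropylsilyloxy)phenyl]oxirane-2-carbaldehyde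
Conditions: SO3·pyridine, DMSO, i-Pr2NEt, CH2Cl2, 0 °C
Reagents that add atoms: none
Why: Parikh–Doering oxidation runs under basic, non-ionising conditions suited to the acid-labile benzylic epoxide; the quaternary centre cannot epimerise, and the descriptor changes to S only because CHO now outranks the ring CH2.

Step 9
Reactants: 13 the (2S)-epoxy aldehyde of step 8
Product: 14 (2S)-2-[2-methoxy-3-(3-methylbut-2-en-1-yl)-4-(triisopropylsilyloxy)phenyl]oxirane-2-carboxylic acid
Conditions: NaClO2, NaH2PO4, 2-methylbut-2-ene (large excess), t-BuOH/H2O, 0 °C → rt; acidify cold to pH 4, use at once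
Reagents that add atoms: sodium chlorite, [Na+].[O-]Cl=O
Why: Pinnick oxidation; the sacrificial olefin in excess intercepts hypochlorous acid and so protects the prenyl group and the electron-rich arene. The carboxyl group now next to the epoxide disfavours its ionisation, and the acid is used without storage.

Step 10
Reactants: 15 3,5-dimethoxyphenol
Product: 16 2-bromo-3,5-dimethoxyphenol
Conditions: NBS (1.0 equiv, slow addition), i-Pr2NH (10 mol %), CH2Cl2, −78 → 0 °C
Reagents that add atoms: N-bromosuccinimide, O=C1CCC(=O)N1Br
Why: Amine-mediated ortho-selective bromination of a phenol: the N-bromoamine is delivered through hydrogen bonding to the hydroxyl, favouring the position between OH and OMe over the position para to OH; slow addition at low temperature limits dibromination.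

Step 11
Reactants: 14 the (2S)-glycidic acid of step 9; 16 2-bromo-3,5-dimethoxyphenol
Product: 17 2-bromo-3,5-dimethoxyphenyl (2S)-2-[2-methoxy-3-(3-methylbut-2-en-1-yl)-4-(triisopropylsilyloxy)phenyl]oxirane-2-carboxylate
Conditions: EDC·HCl, DMAP, CH2Cl2, 0 °C → rt
Reagents that add atoms: none
Why: Steglich esterification; the acylpyridinium intermediate is readily captured by a phenol, and the neutral conditions leave the epoxide and the stereocentre untouched.

Step 12
Reactants: 17 the 2-bromo-3,5-dimethoxyphenyl (2S)-glycidate of step 11
Product: 20 (3S)-3-hydroxy-5,7-dimethoxy-3-[2-methoxy-3-(3-methylbut-2-en-1-yl)-4-(triisopropylsilyloxy)phenyl]-2,3-dihydro-4H-chromen-4-one, via aryllithium 18 (not isolated), via lithium 2-acylphenoxide 19 (not isolated)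
Conditions: t-BuLi (2.1 equiv), THF, −100 → −78 °C; then DMPU, −78 → 0 °C; aq. NH4Cl
Reagents that add atoms: none
Why: Proposed new method: t-BuLi exchanges the bromine flanked by the two ring oxygens faster than it adds to the hindered, α-quaternary ester carbonyl at −100 °C, and aryllithium 18 attacks its own ester through a four-membered tetrahedral intermediate whose collapse moves the acyl group from O1 to C4a and forms C4–C4a (closest known reaction type: the anionic ortho-Fries rearrangement of aryl esters triggered by halogen–lithium exchange). The lithium phenoxide 19 so released is an ortho-hydroxyaryl epoxy ketone, the substrate class that closes to 3-hydroxychromanones under base (the cyclisation manifold of the Algar–Flynn–Oyamada reaction), and on warming it displaces the epoxide oxygen at the methylene C2 by SN2, forming O1–C2 and closing ring C in a 6-endo-tet mode. The competing 5-exo closure would need substitution at the fully substituted, aryl- and acyl-bearing C3 and is sterically excluded under these basic, non-ionising conditions. No stereocentre is formed: C3 keeps all four of its bonds, so its configuration is the one set in step 7, and the lack of a hydrogen at C3 rules out enolisation or retro-oxa-Michael opening of the product alkoxide. The second equivalent of t-BuLi only destroys the tert-butyl bromide, so no strong base is left when ketone 19 appears. What is new is the relay of the two stages in one flask on a glycidate; each stage has precedent on its own.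

Step 13
Reactants: 20 the 5,7-dimethoxy chromanone of step 12
Product: 21 (3S)-3,5-dihydroxy-7-methoxy-3-[2-methoxy-3-(3-methylbut-2-en-1-yl)-4-(triisopropylsilyloxy)phenyl]-2,3-dihydro-4H-chromen-4-one
Conditions: BCl3 (1 M in CH2Cl2, 3 equiv), CH2Cl2, −78 → −40 °C; MeOH, aq. NaHCO3
Reagents that add atoms: none
Why: Chelation-controlled demethylation: boron bound to the C4 carbonyl activates only the peri 5-methoxy group, whose methyl is removed by chloride, while the 7- and 2′-methoxy groups cannot form that six-membered chelate. The low temperature is meant to spare the prenyl olefin and the silyl ether, and the borate formed at the 3-hydroxyl is cleaved on methanolic work-up.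

Step 14
Reactants: 21 the 4′-O-silyl ether of step 13
Product: 22 (3S)-3,5-dihydroxy-3-[4-hydroxy-2-methoxy-3-(3-methylbut-2-en-1-yl)phenyl]-7-methoxy-2,3-dihydro-4H-chromen-4-one (target)
Conditions: Bu4NF, AcOH (1:1), THF, 0 °C
Reagents that add atoms: none
Why: Fluoride cleavage of the aryl silyl ether; the acetic acid buffer keeps the liberated phenoxide protonated, so that the base-sensitive α-ketol and the para-hydroxybenzylic carbinol are not exposed to a free phenoxide.

## Compound list

1 | 4-bromo-3-methoxyphenol | COc1cc(O)ccc1Br | starting material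
2 | 1-bromo-2-methoxy-4-(methoxymethoxy)benzene | COCOc1ccc(Br)c(OC)c1 | intermediate
3 | 1-bromo-3-methylbut-2-ene (prenyl bromide) | CC(C)=CCBr | starting material
4 | [3-bromo-2-methoxy-6-(methoxymethoxy)phenyl]lithium | [Li]c1c(OC)c(Br)ccc1OCOC | intermediate (not isolated)
5 | 1-bromo-2-methoxy-4-(methoxymethoxy)-3-(3-methylbut-2-en-1-yl)benzene | COCOc1ccc(Br)c(OC)c1CC=C(C)C | intermediate
6 | 4-bromo-3-methoxy-2-(3-methylbut-2-en-1-yl)phenol | COc1c(Br)ccc(O)c1CC=C(C)C | intermediate
7 | [4-bromo-3-methoxy-2-(3-methylbut-2-en-1-yl)phenoxy]triisopropylsilane | COc1c(Br)ccc(O[Si](C(C)C)(C(C)C)C(C)C)c1CC=C(C)C | intermediate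
8 | [2-methoxy-3-(3-methylbut-2-en-1-yl)-4-(triisopropylsilyloxy)phenyl]lithium | [Li]c1ccc(O[Si](C(C)C)(C(C)C)C(C)C)c(CC=C(C)C)c1OC | intermediate (not isolated)
9 | 2-[2-methoxy-3-(3-methylbut-2-en-1-yl)-4-(triisopropylsilyloxy)phenyl]-4,4,5,5-tetramethyl-1,3,2-dioxaborolane | COc1c(B2OC(C)(C)C(C)(C)O2)ccc(O[Si](C(C)C)(C(C)C)C(C)C)c1CC=C(C)C | intermediate
10 | 2-bromoprop-2-en-1-ol | OCC(Br)=C | starting material
11 | 2-[2-methoxy-3-(3-methylbut-2-en-1-yl)-4-(triisopropylsilyloxy)phenyl]prop-2-en-1-ol | C=C(CO)c1ccc(O[Si](C(C)C)(C(C)C)C(C)C)c(CC=C(C)C)c1OC | intermediate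
12 | [(2R)-2-[2-methoxy-3-(3-methylbut-2-en-1-yl)-4-(triisopropylsilyloxy)phenyl]oxiran-2-yl]methanol | OC[C@]1(c2ccc(O[Si](C(C)C)(C(C)C)C(C)C)c(CC=C(C)C)c2OC)CO1 | intermediate
13 | (2S)-2-[2-methoxy-3-(3-methylbut-2-en-1-yl)-4-(triisopropylsilyloxy)phenyl]oxirane-2-carbaldehyde | O=C[C@]1(c2ccc(O[Si](C(C)C)(C(C)C)C(C)C)c(CC=C(C)C)c2OC)CO1 | intermediate
14 | (2S)-2-[2-methoxy-3-(3-methylbut-2-en-1-yl)-4-(triisopropylsilyloxy)phenyl]oxirane-2-carboxylic acid | OC(=O)[C@]1(c2ccc(O[Si](C(C)C)(C(C)C)C(C)C)c(CC=C(C)C)c2OC)CO1 | intermediate
15 | 3,5-dimethoxyphenol | COc1cc(O)cc(OC)c1 | starting material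
16 | 2-bromo-3,5-dimethoxyphenol | COc1cc(OC)c(Br)c(O)c1 | intermediate
17 | 2-bromo-3,5-dimethoxyphenyl (2S)-2-[2-methoxy-3-(3-methylbut-2-en-1-yl)-4-(triisopropylsilyloxy)phenyl]oxirane-2-carboxylate | COc1cc(OC)c(Br)c(c1)OC(=O)[C@]2(c3ccc(O[Si](C(C)C)(C(C)C)C(C)C)c(CC=C(C)C)c3OC)CO2 | intermediate
18 | 2-lithio-3,5-dimethoxyphenyl (2S)-2-[2-methoxy-3-(3-methylbut-2-en-1-yl)-4-(triisopropylsilyloxy)phenyl]oxirane-2-carboxylate | COc1cc(OC)c([Li])c(c1)OC(=O)[C@]2(c3ccc(O[Si](C(C)C)(C(C)C)C(C)C)c(CC=C(C)C)c3OC)CO2 | intermediate (not isolated)
19 | lithium 3,5-dimethoxy-2-{[(2S)-2-[2-methoxy-3-(3-methylbut-2-en-1-yl)-4-(triisopropylsilyloxy)phenyl]oxiran-2-yl]carbonyl}phenoxide | COc1cc(OC)c(C(=O)[C@]2(c3ccc(O[Si](C(C)C)(C(C)C)C(C)C)c(CC=C(C)C)c3OC)CO2)c(O[Li])c1 | intermediate (not isolated)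
20 | (3S)-3-hydroxy-5,7-dimethoxy-3-[2-methoxy-3-(3-methylbut-2-en-1-yl)-4-(triisopropylsilyloxy)phenyl]-2,3-dihydro-4H-chromen-4-one | COc1cc(OC)c2c(c1)OC[C@@](O)(c3ccc(O[Si](C(C)C)(C(C)C)C(C)C)c(CC=C(C)C)c3OC)C2=O | intermediate
21 | (3S)-3,5-dihydroxy-7-methoxy-3-[2-methoxy-3-(3-methylbut-2-en-1-yl)-4-(triisopropylsilyloxy)phenyl]-2,3-dihydro-4H-chromen-4-one | COc1cc(O)c2c(c1)OC[C@@](O)(c3ccc(O[Si](C(C)C)(C(C)C)C(C)C)c(CC=C(C)C)c3OC)C2=O | intermediate
22 | (3S)-3,5-dihydroxy-3-[4-hydroxy-2-methoxy-3-(3-methylbut-2-en-1-yl)phenyl]-7-methoxy-2,3-dihydro-4H-chromen-4-one | COc1cc(O)c2c(c1)OC[C@@](O)(c1ccc(O)c(CC=C(C)C)c1OC)C2=O | target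

## Step count and least certain steps

Total: 14 steps. Longest linear sequence: 13 steps (steps 1–9 and 11–14; step 10 is the one-step side branch to phenol 16).

**Step 12 (key step, proposed new method).**
- What may go wrong: the alkyllithium may add to the ester carbonyl or open the epoxide before exchange is complete, the acyl transfer may go partly between molecules, or the lithium phenoxide may close sluggishly, so that the α-ketol product sits under basic conditions for too long.
- Fallback (known reactions only), from boronate 9 back to 20: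
  - Commercial 1-(2-hydroxy-4,6-dimethoxyphenyl)ethanone is condensed with N,N-dimethylformamide dimethyl acetal to the enaminone (E)-3-(dimethylamino)-1-(2-hydroxy-4,6-dimethoxyphenyl)prop-2-en-1-one F1.
  - Iodine cyclises it to 3-iodo-5,7-dimethoxy-4H-chromen-4-one F2.
  - Suzuki–Miyaura coupling of F2 with 9 (Pd(dppf)Cl2, K2CO3) gives the isoflavone 5,7-dimethoxy-3-[2-methoxy-3-(3-methylbut-2-en-1-yl)-4-(triisopropylsilyloxy)phenyl]-4H-chromen-4-one F3.
  - Conjugate reduction with LiBH(s-Bu)3 at −78 °C gives the racemic isoflavanone 5,7-dimethoxy-3-[2-methoxy-3-(3-methylbut-2-en-1-yl)-4-(triisopropylsilyloxy)phenyl]-2,3-dihydro-4H-chromen-4-one F4.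
  - The potassium enolate of F4 (KN(SiMe3)2, −78 °C) is hydroxylated with an enantiopure (camphorsulfonyl)oxaziridine, the antipode of the reagent being chosen to give the (S)-carbinol 20.
  - C3 is then set by reagent-controlled enolate oxidation instead of by the epoxide.

**Step 7 (asymmetric epoxidation).**
- What may go wrong: the epoxide is benzylic to a ring with ortho- and para-oxygen donors, so it may ionise and open at titanium or on silica, which lowers yield and optical purity.
- Fallback, from 11 back to 13: oxidise 11 with MnO2 to the enal 2-[2-methoxy-3-(3-methylbut-2-en-1-yl)-4-(triisopropylsilyloxy)phenyl]prop-2-enal F5. Epoxidise F5 nucleophilically with H2O2 under iminium catalysis by a diarylprolinol silyl ether; this attacks only the electron-poor double bond and gives 13 directly. The epoxide is then made only when the deactivating carbonyl group is already beside it.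

**Step 13 (demethylation).**
- What may go wrong: the HCl released when the 3-hydroxyl is borylated may add to the prenyl olefin, the borate at O3 may direct cleavage of the 2′-methoxy group, or the tertiary benzylic C–O bond may ionise.
- Fallback, from acid 14 back to target 22, replacing the 5-O-methyl by a second silyl group so that no Lewis acid is needed after ring closure:
  - 5-Methoxyresorcinol is converted into 1-methoxy-3,5-bis(methoxymethoxy)benzene F6.
  - F6 is lithiated between the two acetal oxygens (n-BuLi) and brominated with 1,2-dibromotetrachloroethane to 2-bromo-5-methoxy-1,3-bis(methoxymethoxy)benzene F7.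
  - Methanolic HCl gives 2-bromo-5-methoxybenzene-1,3-diol F8.
  - One equivalent of TIPSCl gives 2-bromo-5-methoxy-3-(triisopropylsilyloxy)phenol F9.
  - Steglich esterification of F9 with 14 gives 2-bromo-5-methoxy-3-(triisopropylsilyloxy)phenyl (2S)-2-[2-methoxy-3-(3-methylbut-2-en-1-yl)-4-(triisopropylsilyloxy)phenyl]oxirane-2-carboxylate F10.
  - The cascade of step 12 on F10 gives (3S)-3-hydroxy-7-methoxy-3-[2-methoxy-3-(3-methylbut-2-en-1-yl)-4-(triisopropylsilyloxy)phenyl]-5-(triisopropylsilyloxy)-2,3-dihydro-4H-chromen-4-one F11.
  - Both silyl ethers of F11 are removed together with Bu4NF/AcOH to give 22.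

**Step 2 (metalation and prenylation).**
- What may go wrong: the hindered aryllithium may be alkylated slowly or at the tertiary end of the allylic bromide, and a long-lived aryllithium may scramble bromine with unreacted 2 or lose LiBr after deprotonation next to bromine.
- Fallback, from 2 back to 5: lithiate 2 as before and trap at −78 °C with the small, symmetrical allyl bromide to give 1-bromo-2-methoxy-4-(methoxymethoxy)-3-(prop-2-en-1-yl)benzene F12. Convert the allyl group into the prenyl group by olefin cross-metathesis with 2-methylbut-2-ene and the second-generation Grubbs catalyst.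

**Step 10 (bromination of ring A).**
- What may go wrong: substitution para to the hydroxyl (between the two methoxy groups) and double bromination may compete with the desired ortho attack.
- Fallback, from 15 back to 16: acylate 15 with diethylcarbamoyl chloride to 3,5-dimethoxyphenyl diethylcarbamate F13. Lithiate F13 ortho to the carbamate (s-BuLi, TMEDA, −78 °C, kept cold to prevent carbamoyl migration) and brominate with 1,2-dibromotetrachloroethane to 2-bromo-3,5-dimethoxyphenyl diethylcarbamate F14. Hydrolyse F14 with NaOH in aqueous ethanol to 16.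

## Further compounds

F1 | step 12 | (E)-3-(dimethylamino)-1-(2-hydroxy-4,6-dimethoxyphenyl)prop-2-en-1-one | CN(C)/C=C/C(=O)c1c(O)cc(OC)cc1OC
F2 | step 12 | 3-iodo-5,7-dimethoxy-4H-chromen-4-one | COc1cc(OC)c2c(c1)occ(I)c2=O
F3 | step 12 | 5,7-dimethoxy-3-[2-methoxy-3-(3-methylbut-2-en-1-yl)-4-(triisopropylsilyloxy)phenyl]-4H-chromen-4-one | COc1cc(OC)c2c(c1)occ(-c3ccc(O[Si](C(C)C)(C(C)C)C(C)C)c(CC=C(C)C)c3OC)c2=O
F4 | step 12 | racemic 5,7-dimethoxy-3-[2-methoxy-3-(3-methylbut-2-en-1-yl)-4-(triisopropylsilyloxy)phenyl]-2,3-dihydro-4H-chromen-4-one | COc1cc(OC)c2c(c1)OCC(c3ccc(O[Si](C(C)C)(C(C)C)C(C)C)c(CC=C(C)C)c3OC)C2=O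
F5 | step 7 | 2-[2-methoxy-3-(3-methylbut-2-en-1-yl)-4-(triisopropylsilyloxy)phenyl]prop-2-enal | C=C(C=O)c1ccc(O[Si](C(C)C)(C(C)C)C(C)C)c(CC=C(C)C)c1OC
F6 | step 13 | 1-methoxy-3,5-bis(methoxymethoxy)benzene | COCOc1cc(OC)cc(OCOC)c1
F7 | step 13 | 2-bromo-5-methoxy-1,3-bis(methoxymethoxy)benzene | COCOc1cc(OC)cc(OCOC)c1Br
F8 | step 13 | 2-bromo-5-methoxybenzene-1,3-diol | COc1cc(O)c(Br)c(O)c1
F9 | step 13 | 2-bromo-5-methoxy-3-(triisopropylsilyloxy)phenol | COc1cc(O)c(Br)c(O[Si](C(C)C)(C(C)C)C(C)C)c1
F10 | step 13 | 2-bromo-5-methoxy-3-(triisopropylsilyloxy)phenyl (2S)-2-[2-methoxy-3-(3-methylbut-2-en-1-yl)-4-(triisopropylsilyloxy)phenyl]oxirane-2-carboxylate | COc1cc(O[Si](C(C)C)(C(C)C)C(C)C)c(Br)c(c1)OC(=O)[C@]2(c3ccc(O[Si](C(C)C)(C(C)C)C(C)C)c(CC=C(C)C)c3OC)CO2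
F11 | step 13 | (3S)-3-hydroxy-7-methoxy-3-[2-methoxy-3-(3-methylbut-2-en-1-yl)-4-(triisopropylsilyloxy)phenyl]-5-(triisopropylsilyloxy)-2,3-dihydro-4H-chromen-4-one | COc1cc(O[Si](C(C)C)(C(C)C)C(C)C)c2c(c1)OC[C@@](O)(c3ccc(O[Si](C(C)C)(C(C)C)C(C)C)c(CC=C(C)C)c3OC)C2=O
F12 | step 2 | 1-bromo-2-methoxy-4-(methoxymethoxy)-3-(prop-2-en-1-yl)benzene | COCOc1ccc(Br)c(OC)c1CC=C
F13 | step 10 | 3,5-dimethoxyphenyl diethylcarbamate | CCN(CC)C(=O)Oc1cc(OC)cc(OC)c1
F14 | step 10 | 2-bromo-3,5-dimethoxyphenyl diethylcarbamate | CCN(CC)C(=O)Oc1cc(OC)cc(OC)c1Br
A1 | alternative 1 | methyl 2-diazo-2-[2-methoxy-3-(3-methylbut-2-en-1-yl)-4-(triisopropylsilyloxy)phenyl]acetate | COC(=O)C(=[N+]=[N-])c1ccc(O[Si](C(C)C)(C(C)C)C(C)C)c(CC=C(C)C)c1OC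
A2 | alternative 1 | benzyl alcohol | OCc1ccccc1
A3 | alternative 1 | formaldehyde | C=O
A4 | alternative 1 | methyl (2S)-2-(benzyloxy)-3-hydroxy-2-[2-methoxy-3-(3-methylbut-2-en-1-yl)-4-(triisopropylsilyloxy)phenyl]propanoate | COC(=O)[C@](OCc1ccccc1)(c1ccc(O[Si](C(C)C)(C(C)C)C(C)C)c(CC=C(C)C)c1OC)CO
A5 | alternative 2 | (3S)-3-hydroxy-3-[2-methoxy-3-(3-methylbut-2-en-1-yl)-4-(triisopropylsilyloxy)phenyl]-5-(phenylsulfinyl)-2,3-dihydro-4H-pyran-4-one | O=C1C(S(=O)c2ccccc2)=COC[C@@]1(O)c3ccc(O[Si](C(C)C)(C(C)C)C(C)C)c(CC=C(C)C)c3OC
A6 | alternative 2 | 1,3-dimethoxy-1-(trimethylsilyloxy)buta-1,3-diene | C=C(OC)C=C(OC)O[Si](C)(C)C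
A7 | alternative 2 | (3S)-3,5-dihydroxy-7-methoxy-3-[2-methoxy-3-(3-methylbut-2-en-1-yl)-4-(triisopropylsilyloxy)phenyl]-2,3-dihydro-4H-chromen-4-one | COc1cc(O)c2c(c1)OC[C@@](O)(c1ccc(O[Si](C(C)C)(C(C)C)C(C)C)c(CC=C(C)C)c1OC)C2=O
A8 | alternative 3 | 2-(tert-butyldimethylsilyloxy)-4-methoxy-6-{2-[2-methoxy-3-(3-methylbut-2-en-1-yl)-4-(triisopropylsilyloxy)phenyl]-2-oxoethoxy}benzaldehyde | O=Cc1c(O[Si](C)(C)C(C)(C)C)cc(OC)cc1OCC(=O)c1ccc(O[Si](C(C)C)(C(C)C)C(C)C)c(CC=C(C)C)c1OC
A9 | alternative 3 | (3S)-5-(tert-butyldimethylsilyloxy)-3-hydroxy-7-methoxy-3-[2-methoxy-3-(3-methylbut-2-en-1-yl)-4-(triisopropylsilyloxy)phenyl]-2,3-dihydro-4H-chromen-4-one | COc1cc(O[Si](C)(C)C(C)(C)C)c2c(c1)OC[C@@](O)(c1ccc(O[Si](C(C)C)(C(C)C)C(C)C)c(CC=C(C)C)c1OC)C2=O
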